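The route rests on cutting the C3–C3a bond of the dihydrofuran (ring B), which joins the methyl-bearing carbon C3 to arene ring A. The feature exploited is the CH–CH3 unit at C3 next to the O1-bound benzylic centre C2: C3 and its methyl group are a vinyl group in disguise. The precursor is an ortho-iodoaryl (S)-1-arylallyl ether, made by iridium-catalysed asymmetric allylic etherification. An aryl radical at C3a closes ring B by 5-exo-trig attack, turns the alkene terminus into the methyl group and sets C3 trans to the C2 aryl group in one operation. Bromine masks the phenol of ring C (the C2 aryl group), and an allyl group masks the propenyl chain.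

Key step: step 5

Assumption: the (Sa,Sc,Sc) ligand of step 4 is taken to deliver the (S)-ether 8. If the sense of induction proves opposite, the equally available mirror-image ligand is used.

Step 1
Reactants: 1 eugenol (4-allyl-2-methoxyphenol)
Product: 2 4-allyl-2-iodo-6-methoxyphenol
Conditions: NaI, aq. NaOCl (slow addition), NaOH, MeOH, 0 °C; acidic work-up
Reagents that add atoms: sodium iodide, [Na+].[I-]
Why: Electrophilic aromatic iodination of the phenolate with hypoiodite made in situ should go to the only free position ortho to the phenolate oxygen (para is blocked), because the isolated terminal alkene is far less nucleophilic than the phenolate ring.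

Step 2
Reactants: 3 3-bromo-4,5-dimethoxybenzaldehyde
Product: 4 1-bromo-5-ethenyl-2,3-dimethoxybenzene
Conditions: Ph3PCH3Br, KOtBu, THF, 0 °C to rt
Reagents that add atoms: methyltriphenylphosphonium bromide, C[P+](c1ccccc1)(c1ccccc1)c1ccccc1.[Br-]
Why: Wittig methylenation of an aromatic aldehyde with the non-stabilised ylide is reliable and leaves the aryl bromide and the methyl ethers untouched.

Step 3
Reactants: 4 1-bromo-5-ethenyl-2,3-dimethoxybenzene; 5 allyl methyl carbonate (3 equiv)
Product: 6 (E)-3-(3-bromo-4,5-dimethoxyphenyl)prop-2-en-1-yl methyl carbonate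
Conditions: second-generation Hoveyda–Grubbs catalyst (3 mol %), CH2Cl2, 40 °C
Reagents that add atoms: none
Why: Olefin cross-metathesis of a styrene with an excess of a protected allylic alcohol should give the conjugated (E)-cinnamyl carbonate under thermodynamic control, driven by loss of ethylene.

Step 4
Reactants: 2 4-allyl-2-iodo-6-methoxyphenol; 6 (E)-3-(3-bromo-4,5-dimethoxyphenyl)prop-2-en-1-yl methyl carbonate
Product: 8 (S)-5-allyl-2-{[1-(3-bromo-4,5-dimethoxyphenyl)prop-2-en-1-yl]oxy}-1-iodo-3-methoxybenzene, via sodium aryloxide 7 (not isolated)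
Conditions: 2, NaH, THF, 0 °C; then 6, [Ir(cod)Cl]2 (2 mol %), (Sa,Sc,Sc)-O,O'-(1,1'-binaphthyl-2,2'-diyl)-N,N-bis(1-phenylethyl)phosphoramidite (4 mol %), THF, rt; aqueous work-up
Reagents that add atoms: none
Why: In this iridium-catalysed asymmetric allylic etherification of a linear cinnamyl carbonate, the aryloxide should attack the aryl-substituted terminus of the allyl-iridium intermediate anti to the metal and give the branched ether, with the cyclometalated phosphoramidite complex fixing the face of attack and hence the (S) centre that becomes C2.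

Step 5
Reactants: 8 (S)-5-allyl-2-{[1-(3-bromo-4,5-dimethoxyphenyl)prop-2-en-1-yl]oxy}-1-iodo-3-methoxybenzene
Product: 9 (2S,3S)-5-allyl-2-(3-bromo-4,5-dimethoxyphenyl)-7-methoxy-3-methyl-2,3-dihydrobenzofuran
Conditions: Bu3SnH (1.1 equiv), Et3B (0.2 equiv), air, toluene (0.02 M), 0 °C
Reagents that add atoms: none
Why: Stannyl radicals started by Et3B and air abstract iodine from C3a, the σ-aryl radical adds to the internal carbon of the neighbouring vinyl group to form the C3a–C3 bond, and the primary radical so formed takes a hydrogen atom from Bu3SnH, so that the former alkene terminus becomes the C3 methyl group. The closest known reaction type is the tin hydride-mediated aryl radical cyclisation of ortho-haloaryl allyl ethers to 3-methyl-2,3-dihydrobenzofurans. Ring B closes in the 5-exo-trig mode, which is kinetically far ahead of 6-endo attack, and the hydride concentration chosen should trap the primary radical before a neophyl-type 1,2-aryl shift can enlarge the ring to a chroman. C3 is set by 1,2-induction from C2: in the envelope-like transition state the C2 aryl group lies pseudo-equatorial and the CH2 terminus of the alkene turns away from it, which should give the 2,3-trans (2S,3S) isomer, while C2 itself is not touched. The step needs chemoselectivity for C–I over the C–Br bond of ring C and for the vinyl over the allyl group; the first is secured by the much weaker C–I bond together with about one equivalent of hydride at 0 °C, the second by the short tether that makes closure onto the vinyl group unimolecular and very fast.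

Step 6
Reactants: 9 (2S,3S)-5-allyl-2-(3-bromo-4,5-dimethoxyphenyl)-7-methoxy-3-methyl-2,3-dihydrobenzofuran
Product: 10 (2S,3S)-2-(3-bromo-4,5-dimethoxyphenyl)-7-methoxy-3-methyl-5-[(E)-prop-1-enyl]-2,3-dihydrobenzofuran
Conditions: RuHCl(CO)(PPh3)3 (2 mol %), toluene, 80 °C
Reagents that add atoms: none
Why: Ruthenium hydride-catalysed alkene isomerisation (hydrometalation then β-hydride elimination) should move the terminal double bond into conjugation with ring A and stop there, the (E)-propenylarene being the thermodynamically preferred isomer and no stereocentre being affected.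

Step 7
Reactants: 10 (2S,3S)-2-(3-bromo-4,5-dimethoxyphenyl)-7-methoxy-3-methyl-5-[(E)-prop-1-enyl]-2,3-dihydrobenzofuran
Product: 11 5-{(2S,3S)-7-methoxy-3-methyl-5-[(E)-prop-1-enyl]-2,3-dihydrobenzofuran-2-yl}-2,3-dimethoxyphenol (target)
Conditions: Pd2(dba)3 (2 mol %), tBuXPhos (8 mol %), KOH (3 equiv), 1,4-dioxane/H2O, 100 °C; acidic work-up
Reagents that add atoms: potassium hydroxide, [K+].[OH-]
Why: Palladium-catalysed hydroxylation of an aryl bromide (C–O cross-coupling with hydroxide on a bulky biarylphosphine catalyst) should replace bromine by OH at the only carbon–halogen bond left, under basic conditions that do not touch C2, C3 or the (E)-alkene.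

Compound list
1 | eugenol (4-allyl-2-methoxyphenol) | C=CCc1ccc(O)c(OC)c1 | starting material
2 | 4-allyl-2-iodo-6-methoxyphenol | C=CCc1cc(I)c(O)c(OC)c1 | intermediate
3 | 3-bromo-4,5-dimethoxybenzaldehyde | COc1cc(C=O)cc(Br)c1OC | starting material
4 | 1-bromo-5-ethenyl-2,3-dimethoxybenzene | C=Cc1cc(Br)c(OC)c(OC)c1 | intermediate
5 | allyl methyl carbonate | C=CCOC(=O)OC | starting material
6 | (E)-3-(3-bromo-4,5-dimethoxyphenyl)prop-2-en-1-yl methyl carbonate | COC(=O)OC/C=C/c1cc(Br)c(OC)c(OC)c1 | intermediate
7 | sodium 4-allyl-2-iodo-6-methoxyphenolate (not isolated) | [Na+].[O-]c1c(I)cc(CC=C)cc1OC | intermediate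
8 | (S)-5-allyl-2-{[1-(3-bromo-4,5-dimethoxyphenyl)prop-2-en-1-yl]oxy}-1-iodo-3-methoxybenzene | C=C[C@@H](c1cc(Br)c(OC)c(OC)c1)Oc1c(I)cc(CC=C)cc1OC | intermediate
9 | (2S,3S)-5-allyl-2-(3-bromo-4,5-dimethoxyphenyl)-7-methoxy-3-methyl-2,3-dihydrobenzofuran | C=CCc1cc(OC)c2c(c1)[C@H](C)[C@@H](c1cc(Br)c(OC)c(OC)c1)O2 | intermediate
10 | (2S,3S)-2-(3-bromo-4,5-dimethoxyphenyl)-7-methoxy-3-methyl-5-[(E)-prop-1-enyl]-2,3-dihydrobenzofuran | C/C=C/c1cc(OC)c2c(c1)[C@H](C)[C@@H](c1cc(Br)c(OC)c(OC)c1)O2 | intermediate
11 | 5-{(2S,3S)-7-methoxy-3-methyl-5-[(E)-prop-1-enyl]-2,3-dihydrobenzofuran-2-yl}-2,3-dimethoxyphenol | C/C=C/c1cc(OC)c2c(c1)[C@H](C)[C@@H](c1cc(O)c(OC)c(OC)c1)O2 | target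

Total step count: 7
Longest linear sequence: 6 steps (3, 4, 6, 8, 9, 10, 11)

Steps most likely to fail

**Step 5 (key step).**
- What may go wrong:
  - insufficient facial selectivity when the aryl radical attacks the vinyl group, which erodes trans over cis;
  - premature hydrogen transfer to the aryl radical;
  - over-reduction at the C–Br bond.
- Fallback: both centres are fixed before ring closure, and the same C3–C3a bond is then made by a stereospecific polar displacement. The fallback sets out from styrene 4 (and uses aryloxide 7) and comes back at 9.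
- Cross-metathesis of 4 with cis-but-2-ene (second-generation Hoveyda–Grubbs catalyst, CH2Cl2) should give the (E)-propenylarene F1. Shi epoxidation with the enantiomer of the fructose-derived ketone (KHSO5, K2CO3, MeCN/dimethoxymethane/water, 0 °C) should give the (2S,3S)-epoxide F2. Aryloxide 7 (DMF, 60 °C) should open this at the benzylic carbon with inversion to the (1R,2S)-aryloxy alcohol F3.
- Tosylation (TsCl, pyridine) gives the secondary tosylate F4. Selective iodine–magnesium exchange (iPrMgCl·LiCl, THF, −20 °C) gives the arylmagnesium chloride F5. Copper catalysis (CuI, TMEDA, LiOMe, 0 °C) should then close ring B by 5-exo-tet SN2 displacement with inversion at C3. The double inversion of the trans-epoxide delivers 9 as the trans isomer.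

**Step 4.**
- What may go wrong:
  - slow attack of the doubly ortho-substituted aryloxide on the allyl-iridium intermediate;
  - leakage to the linear ether;
  - erosion of enantiomeric purity by reversible ionisation of the product.
- Fallback: the centre is obtained by resolution and transferred stereospecifically. The fallback sets out from aldehyde 3 and comes back at 8.
- Addition of vinylmagnesium bromide (THF, 0 °C) gives the racemic allylic alcohol F6. Kinetic resolution by acylation (Candida antarctica lipase B, vinyl acetate, MTBE) should leave the (S)-alcohol F7 and convert its antipode into the (R)-acetate F8, which is separated.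
- Methyl chloroformate and pyridine give the (S)-branched carbonate F9. Stereoretentive ruthenium-catalysed allylic etherification with phenol 2 ([Cp*Ru(MeCN)3]PF6, K2CO3, THF, rt) should give 8 with branched regiochemistry and net retention by double inversion.

**Step 7.**
- What may go wrong:
  - sluggish oxidative addition into the electron-rich, ortho-methoxylated C–Br bond;
  - competing diaryl ether formation;
  - hydrodebromination.
- Fallback: the C–O bond is made through boron instead of by direct coupling. The fallback sets out from 10 and comes back at 11.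
- Miyaura borylation (B2pin2, Pd(dppf)Cl2, KOAc, 1,4-dioxane, 80 °C) should give the pinacol boronate F10. Oxidation with NaBO3·4H2O (THF/water, rt) converts it into phenol 11 without touching the alkene.

Further compounds
F1 | step 5 | 1-bromo-2,3-dimethoxy-5-[(E)-prop-1-enyl]benzene | C/C=C/c1cc(Br)c(OC)c(OC)c1
F2 | step 5 | (2S,3S)-2-(3-bromo-4,5-dimethoxyphenyl)-3-methyloxirane | C[C@@H]1O[C@H]1c1cc(Br)c(OC)c(OC)c1
F3 | step 5 | (1R,2S)-1-(4-allyl-2-iodo-6-methoxyphenoxy)-1-(3-bromo-4,5-dimethoxyphenyl)propan-2-ol | C[C@H](O)[C@@H](c1cc(Br)c(OC)c(OC)c1)Oc1c(I)cc(CC=C)cc1OC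
F4 | step 5 | (1R,2S)-1-(4-allyl-2-iodo-6-methoxyphenoxy)-1-(3-bromo-4,5-dimethoxyphenyl)propan-2-yl 4-methylbenzenesulfonate | C[C@H](OS(=O)(=O)c1ccc(C)cc1)[C@@H](c1cc(Br)c(OC)c(OC)c1)Oc1c(I)cc(CC=C)cc1OC
F5 | step 5 | arylmagnesium chloride derived from F4 by iodine–magnesium exchange | C[C@H](OS(=O)(=O)c1ccc(C)cc1)[C@@H](c1cc(Br)c(OC)c(OC)c1)Oc1c([Mg]Cl)cc(CC=C)cc1OC
F6 | step 4 | racemic 1-(3-bromo-4,5-dimethoxyphenyl)prop-2-en-1-ol | C=CC(O)c1cc(Br)c(OC)c(OC)c1
F7 | step 4 | (S)-1-(3-bromo-4,5-dimethoxyphenyl)prop-2-en-1-ol | C=C[C@H](O)c1cc(Br)c(OC)c(OC)c1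
F8 | step 4 | (R)-1-(3-bromo-4,5-dimethoxyphenyl)prop-2-en-1-yl acetate | C=C[C@@H](OC(C)=O)c1cc(Br)c(OC)c(OC)c1
F9 | step 4 | (S)-1-(3-bromo-4,5-dimethoxyphenyl)prop-2-en-1-yl methyl carbonate | C=C[C@H](OC(=O)OC)c1cc(Br)c(OC)c(OC)c1
F10 | step 7 | (2S,3S)-2-[3,4-dimethoxy-5-(4,4,5,5-tetramethyl-1,3,2-dioxaborolan-2-yl)phenyl]-7-methoxy-3-methyl-5-[(E)-prop-1-enyl]-2,3-dihydrobenzofuran | C/C=C/c1cc(OC)c2c(c1)[C@H](C)[C@@H](c1cc(B3OC(C)(C)C(C)(C)O3)c(OC)c(OC)c1)O2
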